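How much of L has become X after 3.0 d, and does L or X then hold the larger share? The runs so far and the questions stand below.

the same everywhere: L 0.50 M

|  | E | remark | time |
|---|---|---|---|
| south-west | 0.23 M | run made earlier |  |
| north | 0.95 M | run made earlier |  |
| winter | 0.350 M |  | 3.0 d |
| dawn | 0.700 M |  | 3.0 d |
| midnight | 1.40 M |  | 3.0 d |

| run | time / h | L / % | X / % |
|---|---|---|---|
| south-west | 8.00 | 96 | 3 |
| south-west | 15.0 | 93 | 5 |
| south-west | 20.0 | 90 | 4 |
| south-west | 30.0 | 83 | 11 |
| south-west | 40.0 | 85 | 16 |
| south-west | 48.0 | 85 | 14 |
| north | 2.50 | 95 | 4 |
| north | 8.00 | 85 | 11 |
| north | 15.0 | 79 | 23 |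
| north | 20.0 | 74 | 29 |
| north | 30.0 | 64 | 38 |
| north | 40.0 | 59 | 44 |
| north | 48.0 | 54 | 46 |

(standard deviation of a reading: 2 percentage points)

- which of these there is most of at the end, counted by the L in it, winter (L / X)
- which of these there is most of at the end, counted by the L in it, dawn (L / X)
- which of these there is most of at the end, counted by the L in it, midnight (L / X)
- final amount of the leader among these, as a percentage of the L charged, in winter
- final amount of the leader among these, as a percentage of the L charged, in dawn
- final amount of the leader among these, as a percentage of the L charged, in midnight

Let x be the fraction of charged L turned into X. In the north run the readings of L and X together come to the full charge at 48.0 h, so one L is taken to give one X, and one E per L is the first guess. E then falls linearly in x, and its mean over a run is taken as the charge less half of what x has used.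

A first estimate is first order in L: the logarithm of L's fraction, divided by mean E and time. The north run gives 0.0223 M⁻¹ h⁻¹ at 8.00 h but 0.0154 M⁻¹ h⁻¹ at 48.0 h. That slide looks too wide for a scatter of 2 percentage points.

Second order in L does better. Take the ratio of L turned to L left, divided by mean E and time; this is a pseudo-second-order law with E's mean folded in. The same run then reads 0.0242 M⁻¹ h⁻¹ and, at 48.0 h, the exposure constant K 0.0213 M⁻¹ h⁻¹, a narrower slide than the first.

But the south-west run looks stopped, its X reading 16 % and then 14 %. K from the north run gives that flask 14.2 % at 40.0 h and 16.2 % at 48.0 h. The rise is 2 points against a scatter of 2 points, so the flat pair of readings proves no stop.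

Solving the rule for x at 3.0 d gives 29.7 % in winter, 47.1 % in dawn and 65.4 % in midnight. The leaders are therefore L, L and X, with dawn 2.9 points short of the even split.

One objection remains: x rises fastest early, so the true time-mean of E lies under the arithmetic one. On the rule's own curve the shortfall is 2.79 % in the north run and 4.51 % in midnight. K already carries the first, so midnight's x moves down by 0.39 points.

The forecast names L, L and X at 78 %, 58 % and 71 %, higher than the reckoning here, and adds “midnight stays the least certain”.

The flasks give L at 70.4 % in winter, L at 52.9 % in dawn and X at 65.5 % in midnight.

    L + E → X, rate k1*[L]^2*[E] (k = 7.50 × 10⁻⁴ M⁻² min⁻¹)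
    E → Q (k = 8.20 × 10⁻⁷ min⁻¹)

At the end of midnight the part of charged L left, 35 %, is less than the part of E left, 76 %. K put to midnight at 1.50 d gives 49.4 %, and that flask then holds 50.1 % of X.

A neighbour of midnight holds 1.2 M of L. A rate second order in L scales K with L's charge, to 0.0510 M⁻¹ h⁻¹, and the rule gives 77.5 %. The computed neighbour ends at 73.6 % of X, less than that, with 37 % of its E left.

The earlier runs and the new flask stem from a simulated flask with constants of no real substance, and the scatter is random.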